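I began with the easy step: how fast the solid nucleophile can feed this flask.

electrophile 20 mM; free base 16.0 mM; solid nucleophile 60.0 mM; protic impurity 0.400 mM; time 10 d

    electrophile + nucleophile → acid set free + target (k1 = 0.906 /M/h)
    nucleophile + acid set free ⇌ protonated nucleophile, settled at all times (K2 = 26200 /M)
    acid set free + free base ⇌ salt of the base (K3 = 210 /M, k3 = 27.4 /M/h)
    solid nucleophile ⇌ nucleophile, rate k4*(cs4 - [nucleophile]) while solid is left; crystals form when [nucleophile] > cs4 (cs4 = 0.99 mM, k4 = 0.0116 /h)
    electrophile + acid set free ⇌ idle adduct, settled at all times (K5 = 35 /M)
    protic impurity + free base → quenched reagent (k6 = 6.36 /M/h)

* part of the electrophile that has reacted at 10 d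
* share of free nucleophile in free nucleophile and protonated nucleophile together, at 10 d

- for acid set free the idle adduct is counted in
- as a solid, counted per litre of solution: solid nucleophile
- at the start none of the solid nucleophile is in solution
- run time (flask): 10 d

With no nucleophile in solution, the feed is the dissolution coefficient times the solubility, 0.0115 mM/h. The bench rule says that what dissolves is consumed at once, and on this flask it gave 13.8% of the electrophile in 10 d. That rule needs uptake far faster than dissolution, so I compared two first-order constants. The electrophile as charged takes up free nucleophile with a pseudo-first-order constant u = 0.0181 /h, against 0.0116 /h for dissolution. Their ratio ρ = 1.56 is less than 2, so I judged the flask to lie beyond the rule's border.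

I therefore used the balance level B*, the free nucleophile at which dissolution equals uptake, which is the solubility divided by one plus ρ: 0.386 mM. The flask approaches it with a time constant of 1.40 d. Taking that lag off the run, uptake at B* gave 7.22% of the electrophile, or 1.44 mM of acid set free.

But the comparison drifts, since each target frees acid. At the charged free base, the balance stands at 3.4 parts salt to one of free acid, and free acid of 0.0382 mM protonates half of the nucleophile in solution. Shared between salt and free acid, with protonated nucleophile and idle adduct left out of this rough balance, my acid left 0.331 mM free, more than that, so I took 7.22% as a high estimate and expected less.

The forecast gave 5.4% (4.7% to 6.2%) for the part of the electrophile reacted, c, below my estimate, and 31% (25% to 38%) for the free share of the nucleophile, fr, reasoning: “The base is too weak to hold the acid down completely”.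

The simulation gave 5.71% for c and 30.4% for fr, both inside the forecast's ranges. In the flask, quenching of the protic impurity by free base had 99.2% of its turnover behind it by 2.00 d, and it made no difference to c. Conversion of the electrophile had 45% of its turnover behind it at 5.00 d, while the free share of dissolved nucleophile sank from 87.8% at 1.00 d to 30.4% at 10 d, with free nucleophile then at 0.291 mM, below the B* reckoned for the charged electrophile. For the neighbour charged with 5.0 mM of electrophile, B* gives 0.712 mM and the same reckoning a high estimate of 11.5%. The simulation of that neighbour gave 0.595 mM of free nucleophile and 9.73% for c.

All constants were chosen freely; the rest is arithmetic.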